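The butenolide ring (O–C12(=O)–C11=C7–C6, germacranolide numbering) is read as carbon dioxide inserted between a nucleophilic C11 and an electrophilic C6 that sit cis on the C7=C11 alkene. A (Z)-vinyl iodide carrying an allylic chloride at C6, next to the preformed C4–C5 epoxide, is lithiated, carboxylated with CO2 and closed by intramolecular O-alkylation, so that the C11–C12 and O–C6 bonds form in one flask with inversion at C6. The precursor comes from alkoxide-directed anti-carbomagnesiation of a propargylic alcohol, hydroxyl-directed epoxidation and invertive chlorination. Oxidative cleavage, methallylation, ring-closing metathesis to the ten-membered ring and acylation finish the target.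

Key step: step 10

Remark: locants follow germacranolide numbering (C1–C10 ring, C6 the lactone-oxygen carbon, C11 and C12 the lactone α-carbon and carbonyl, C13 the acetoxymethyl carbon, C14 and C15 the methyls on C10 and C4); the target is 1(10)Z,2S,4R,5R,6S,8S.

Assumption: the facial senses of the reagent-controlled steps 2, 6 and 14 are assigned by analogy with model aldehydes; should one deliver the opposite face, the enantiomeric catalyst or reagent is used.

Step 1
Reactants: 1 methyl 3-methylbut-2-enoate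
Product: 3 tert-butyl{[(1Z)-1-methoxy-3-methylbuta-1,3-dien-1-yl]oxy}dimethylsilane, via lithium dienolate 2 (not isolated)
Conditions: LiN(iPr)2, THF, −78 °C; then TBSCl, DMPU, −78 °C → rt
Reagents that add atoms: tert-butyldimethylsilyl chloride (TBSCl), CC(C)(C)[Si](C)(C)Cl
Why: Kinetic γ-deprotonation of the enoate and O-silylation of the dienolate (silyl ketene acetal formation) should give the vinylogous nucleophile; its ketene-acetal geometry is not stereodetermining later.

Step 2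
Reactants: 3 silyl dienolate; 4 3-(trimethylsilyl)prop-2-ynal
Product: 5 methyl (2E,5S)-5-hydroxy-3-methyl-7-(trimethylsilyl)hept-2-en-6-ynoate
Conditions: SiCl4, (S,S)-binaphthyldiamine-derived bisphosphoramide (5 mol%), CH2Cl2, −78 °C; aq. NaHCO3/KF
Reagents that add atoms: none
Why: Lewis-base-activated SiCl4 vinylogous Mukaiyama aldol, in which the dienolate reacts only at its γ-carbon through an open transition state to give the (E)-enoate, while the chiral phosphoramide-bound silicon cation leaves the Si face of the ynal open and so sets C2 as S.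

Step 3
Reactants: 5 hydroxy ester
Product: 6 methyl (2E,5S)-5-[(tert-butyldimethylsilyl)oxy]-3-methyl-7-(trimethylsilyl)hept-2-en-6-ynoate
Conditions: TBSCl, imidazole, DMF, rt
Reagents that add atoms: tert-butyldimethylsilyl chloride (TBSCl), CC(C)(C)[Si](C)(C)Cl
Why: Standard silylation of a secondary alcohol, needed because a free propargylic hydroxyl would misdirect step 7.

Step 4
Reactants: 6 silyl ether ester
Product: 7 (2E,5S)-5-[(tert-butyldimethylsilyl)oxy]-3-methyl-7-(trimethylsilyl)hept-2-en-6-yn-1-ol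
Conditions: DIBAL-H, CH2Cl2, −78 °C; Rochelle salt
Reagents that add atoms: none
Why: 1,2-Reduction of the conjugated ester to the allylic alcohol by DIBAL-H, which leaves the silyl ether, the silylalkyne and the alkene geometry untouched.

Step 5
Reactants: 7 allylic alcohol
Product: 8 (2E,5S)-5-[(tert-butyldimethylsilyl)oxy]-3-methyl-7-(trimethylsilyl)hept-2-en-6-ynal
Conditions: MnO2, CH2Cl2, rt
Reagents that add atoms: none
Why: Selective allylic oxidation with MnO2 under neutral conditions should give the (E)-enal without isomerisation.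

Step 6
Reactants: 8 enal; 9 tert-butyldimethyl(prop-2-yn-1-yloxy)silane
Product: 10 (4R,5E,8S)-1,8-bis[(tert-butyldimethylsilyl)oxy]-6-methyl-10-(trimethylsilyl)deca-5-en-2,9-diyn-4-ol
Conditions: Me2Zn, (S,S)-ProPhenol (20 mol%), Ph3PO, toluene, 0 °C
Reagents that add atoms: none
Why: Zinc–ProPhenol catalysed asymmetric alkynylation of an enal, in which the dinuclear zinc catalyst delivers the alkynyl group to the Si face and sets C6 as R under catalyst control.

Step 7
Reactants: 10 propargylic alcohol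
Product: 12 (2Z,4R,5E,8S)-1,8-bis[(tert-butyldimethylsilyl)oxy]-3-ethenyl-2-iodo-6-methyl-10-(trimethylsilyl)deca-2,5-dien-9-yn-4-ol, via magnesium chelate 11 (not isolated)
Conditions: CH2=CHMgCl (4 equiv), THF, 65 °C; then I2, −78 → 0 °C
Reagents that add atoms: vinylmagnesium chloride, C=C[Mg]Cl; iodine, II
Why: Alkoxide-directed anti-carbomagnesiation of a propargylic alcohol, in which the vinyl group adds to C7 and magnesium is held at C11 in a five-membered chelate cis to C6, so that iodinolysis with retention gives the Z tetrasubstituted iodide.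

Step 8
Reactants: 12 iodo dienol
Product: 13 (1S,2Z)-4-[(tert-butyldimethylsilyl)oxy]-1-{(2R,3R)-3-[(2S)-2-[(tert-butyldimethylsilyl)oxy]-4-(trimethylsilyl)but-3-yn-1-yl]-3-methyloxiran-2-yl}-2-ethenyl-3-iodobut-2-en-1-ol (threo epoxy alcohol)
Conditions: mCPBA, NaHCO3, CH2Cl2, 0 °C
Reagents that add atoms: 3-chloroperoxybenzoic acid (mCPBA), OOC(=O)c1cccc(Cl)c1
Why: Hydroxyl-directed peracid epoxidation, in which allylic 1,3-strain between the C15 methyl and C6 puts the carbinol hydrogen in the alkene plane so that oxygen is delivered syn to the hydroxyl (threo, 4R,5R), the iodo-diene being too electron-poor to compete.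

Step 9
Reactants: 13 threo epoxy alcohol
Product: 14 tert-butyl{[(2Z,4R)-4-chloro-4-{(2S,3R)-3-[(2S)-2-[(tert-butyldimethylsilyl)oxy]-4-(trimethylsilyl)but-3-yn-1-yl]-3-methyloxiran-2-yl}-3-ethenyl-2-iodobut-2-en-1-yl]oxy}dimethylsilane (erythro chloride, C6 R)
Conditions: PPh3, Cl3CC(O)CCl3, 2,6-di-tert-butylpyridine, CH2Cl2, −20 → 0 °C
Reagents that add atoms: hexachloroacetone, ClC(Cl)(Cl)C(=O)C(Cl)(Cl)Cl
Why: Appel-type chlorination, in which chloride displaces the alkoxyphosphonium by SN2 with inversion at C6 under neutral conditions, the SN2′ path being blocked by the fully substituted C11.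

Step 10
Reactants: 14 erythro chloride
Product: 17 (5S)-3-{[(tert-butyldimethylsilyl)oxy]methyl}-5-{(2R,3R)-3-[(2S)-2-[(tert-butyldimethylsilyl)oxy]-4-(trimethylsilyl)but-3-yn-1-yl]-3-methyloxiran-2-yl}-4-ethenylfuran-2(5H)-one, via alkenyllithium 15 (not isolated), via lithium carboxylate 16 (not isolated)
Conditions: tBuLi (2.0 equiv), Et2O, −95 °C; CO2 (g), −95 → 0 °C; then DMPU, THF, 40 °C
Reagents that add atoms: carbon dioxide, O=C=O
Why: Iodine–lithium exchange at the (Z)-vinyl iodide gives the C11 alkenyllithium 15, which adds to CO2 to form the C11–C12 bond (carboxylate 16); on warming, the carboxylate oxygen displaces the allylic chloride and forms the O–C6 bond. The closest known reaction types are the carboxylation of alkenyllithiums and the cyclisation of (Z)-4-halo-2-enoates to butenolides. The butenolide closes in the 5-exo-tet mode. C6 is set by SN2 inversion of the R chloride, which restores the threo relation to the C4–C5 epoxide that the hydroxyl had in 13, so the two inversions of steps 9 and 10 amount to retention; C2, C4 and C5 are not touched. The step needs exchange at iodine without attack on the chloride or the epoxide (secured by the much faster iodine exchange at −95 °C and exactly two equivalents of tBuLi), O-alkylation at C6 rather than epoxide opening at C5 (five- against six-membered ring, chloride against alkoxide as leaving group), and the cis placement of C11 and C6, which the Z alkene from step 7 fixes.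

Step 11
Reactants: 17 silylated butenolide
Product: 18 (5S)-4-ethenyl-5-{(2R,3R)-3-[(2S)-2-hydroxybut-3-yn-1-yl]-3-methyloxiran-2-yl}-3-(hydroxymethyl)furan-2(5H)-one
Conditions: TBAF, AcOH (1:1), THF, 0 °C → rt
Reagents that add atoms: none
Why: Buffered fluoride desilylation should cleave both silyl ethers and the alkynyl C–Si bond, while the acetic acid keeps the medium too weakly basic to deprotonate C6 and open the epoxide by elimination.

Step 12
Reactants: 18 diol
Product: 19 {(5S)-5-[(2R,3R)-3-[(2S)-2-acetoxybut-3-yn-1-yl]-3-methyloxiran-2-yl]-4-ethenyl-2-oxo-2,5-dihydrofuran-3-yl}methyl acetate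
Conditions: Ac2O, pyridine, DMAP (cat.), CH2Cl2, 0 °C
Reagents that add atoms: acetic anhydride, CC(=O)OC(C)=O
Why: Standard DMAP-catalysed acetylation of the primary and the secondary hydroxyl installs both acetates of the target before the C8 hydroxyl exists.

Step 13
Reactants: 19 diacetate
Product: 21 {(5S)-5-[(2R,3R)-3-[(2S)-2-acetoxybut-3-yn-1-yl]-3-methyloxiran-2-yl]-4-formyl-2-oxo-2,5-dihydrofuran-3-yl}methyl acetate, via diol 20 (not isolated)
Conditions: OsO4 (cat.), NaIO4, 2,6-lutidine, 1,4-dioxane/H2O, rt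
Reagents that add atoms: osmium tetroxide, O=[Os](=O)(=O)=O; sodium periodate, [Na+].[O-]I(=O)(=O)=O
Why: Lemieux–Johnson oxidation, in which OsO4 dihydroxylates the only accessible alkene (the vinyl group, the butenolide alkene being tetrasubstituted and electron-poor and the alkyne inert) and periodate cleaves the diol to the C8 aldehyde.

Step 14
Reactants: 21 aldehyde
Product: 23 {(5S)-5-[(2R,3R)-3-[(2S)-2-acetoxybut-3-yn-1-yl]-3-methyloxiran-2-yl]-4-[(1S)-1-hydroxy-3-methylbut-3-en-1-yl]-2-oxo-2,5-dihydrofuran-3-yl}methyl acetate, via borinate 22 (not isolated)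
Conditions: (−)-Ipc2BOMe, CH2=C(CH3)CH2MgCl, Et2O, −78 → 25 °C; then 21, −78 °C; pH 7 buffer, H2O2, 0 °C
Reagents that add atoms: methallylmagnesium chloride, CC(=C)C[Mg]Cl
Why: Brown methallylation, in which the B-methallyl diisopinocampheylborane adds through a chair-like six-membered transition state to the Si face of the aldehyde under reagent control and sets C8 as S, while esters, lactone and epoxide are inert at −78 °C.

Step 15
Reactants: 23 alkynyl alcohol
Product: 24 {(5S)-5-[(2R,3R)-3-[(2S)-2-acetoxybut-3-en-1-yl]-3-methyloxiran-2-yl]-4-[(1S)-1-hydroxy-3-methylbut-3-en-1-yl]-2-oxo-2,5-dihydrofuran-3-yl}methyl acetate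
Conditions: H2 (1 atm), Pd/CaCO3 poisoned with Pb(OAc)2 (Lindlar catalyst), quinoline, EtOAc, rt
Reagents that add atoms: none
Why: Lindlar semi-hydrogenation should stop at the terminal alkene and leave the 1,1-disubstituted alkene, the epoxide and the esters untouched.

Step 16
Reactants: 24 diene
Product: 25 (1(10)Z,2S,4R,5R,6S,8S)-2,13-diacetoxy-4,5-epoxy-8-hydroxygermacra-1(10),7(11)-dien-12,6-olide
Conditions: second-generation Grubbs catalyst RuCl2(=CHPh)(PCy3)(H2IMes) (10 mol%), 1,4-benzoquinone, toluene (1 mM), 80 °C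
Reagents that add atoms: none
Why: Ring-closing metathesis of the vinyl and the 1,1-disubstituted alkene with loss of ethene, the Z trisubstituted alkene being expected as the less strained product of a reversible closure in a chain pre-organised by the butenolide and the trans-epoxide.

Step 17
Reactants: 25 macrocyclic alcohol
Product: 26 (1(10)Z,2S,4R,5R,6S,8S)-2,13-diacetoxy-4,5-epoxy-8-(methacryloyloxy)germacra-1(10),7(11)-dien-12,6-olide (target, CNP0268364.3)
Conditions: methacrylic anhydride, Et3N, DMAP, CH2Cl2, 0 °C → rt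
Reagents that add atoms: methacrylic anhydride, CC(=C)C(=O)OC(=O)C(C)=C
Why: DMAP-catalysed acylation of the only free hydroxyl (C8) under mildly basic conditions that should not deprotonate C6.

Compound list
1 | methyl 3-methylbut-2-enoate | COC(=O)C=C(C)C | starting material
2 | lithium (1E)-1-methoxy-3-methylbuta-1,3-dien-1-olate | C=C(C)/C=C(/OC)O[Li] | intermediate
3 | tert-butyl{[(1Z)-1-methoxy-3-methylbuta-1,3-dien-1-yl]oxy}dimethylsilane | C=C(C)/C=C(/OC)O[Si](C)(C)C(C)(C)C | intermediate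
4 | 3-(trimethylsilyl)prop-2-ynal | C[Si](C)(C)C#CC=O | starting material
5 | methyl (2E,5S)-5-hydroxy-3-methyl-7-(trimethylsilyl)hept-2-en-6-ynoate | C[Si](C)(C)C#C[C@@H](O)C/C(C)=C/C(=O)OC | intermediate
6 | methyl (2E,5S)-5-[(tert-butyldimethylsilyl)oxy]-3-methyl-7-(trimethylsilyl)hept-2-en-6-ynoate | C[Si](C)(C)C#C[C@@H](O[Si](C)(C)C(C)(C)C)C/C(C)=C/C(=O)OC | intermediate
7 | (2E,5S)-5-[(tert-butyldimethylsilyl)oxy]-3-methyl-7-(trimethylsilyl)hept-2-en-6-yn-1-ol | C[Si](C)(C)C#C[C@@H](O[Si](C)(C)C(C)(C)C)C/C(C)=C/CO | intermediate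
8 | (2E,5S)-5-[(tert-butyldimethylsilyl)oxy]-3-methyl-7-(trimethylsilyl)hept-2-en-6-ynal | C[Si](C)(C)C#C[C@@H](O[Si](C)(C)C(C)(C)C)C/C(C)=C/C=O | intermediate
9 | tert-butyldimethyl(prop-2-yn-1-yloxy)silane | C#CCO[Si](C)(C)C(C)(C)C | starting material
10 | (4R,5E,8S)-1,8-bis[(tert-butyldimethylsilyl)oxy]-6-methyl-10-(trimethylsilyl)deca-5-en-2,9-diyn-4-ol | C[Si](C)(C)C#C[C@@H](O[Si](C)(C)C(C)(C)C)C/C(C)=C/[C@@H](O)C#CCO[Si](C)(C)C(C)(C)C | intermediate
11 | cyclic alkenylmagnesium alkoxide of 12 (2,5-dihydro-1,2-oxamagnesole; Mg on C11 and on the C6 oxygen, vinyl on C7) | C[Si](C)(C)C#C[C@@H](O[Si](C)(C)C(C)(C)C)C/C(C)=C/[C@H]1O[Mg]C(CO[Si](C)(C)C(C)(C)C)=C1C=C | intermediate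
12 | (2Z,4R,5E,8S)-1,8-bis[(tert-butyldimethylsilyl)oxy]-3-ethenyl-2-iodo-6-methyl-10-(trimethylsilyl)deca-2,5-dien-9-yn-4-ol | C[Si](C)(C)C#C[C@@H](O[Si](C)(C)C(C)(C)C)C/C(C)=C/[C@@H](O)/C(C=C)=C(\I)CO[Si](C)(C)C(C)(C)C | intermediate
13 | (1S,2Z)-4-[(tert-butyldimethylsilyl)oxy]-1-{(2R,3R)-3-[(2S)-2-[(tert-butyldimethylsilyl)oxy]-4-(trimethylsilyl)but-3-yn-1-yl]-3-methyloxiran-2-yl}-2-ethenyl-3-iodobut-2-en-1-ol | C[Si](C)(C)C#C[C@@H](O[Si](C)(C)C(C)(C)C)C[C@@]1(C)O[C@@H]1[C@@H](O)/C(C=C)=C(\I)CO[Si](C)(C)C(C)(C)C | intermediate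
14 | tert-butyl{[(2Z,4R)-4-chloro-4-{(2S,3R)-3-[(2S)-2-[(tert-butyldimethylsilyl)oxy]-4-(trimethylsilyl)but-3-yn-1-yl]-3-methyloxiran-2-yl}-3-ethenyl-2-iodobut-2-en-1-yl]oxy}dimethylsilane | C[Si](C)(C)C#C[C@@H](O[Si](C)(C)C(C)(C)C)C[C@@]1(C)O[C@@H]1[C@H](Cl)/C(C=C)=C(\I)CO[Si](C)(C)C(C)(C)C | intermediate
15 | C11 alkenyllithium from 14 (lithium in place of iodine, geometry retained) | C[Si](C)(C)C#C[C@@H](O[Si](C)(C)C(C)(C)C)C[C@@]1(C)O[C@@H]1[C@H](Cl)/C(C=C)=C(\[Li])CO[Si](C)(C)C(C)(C)C | intermediate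
16 | lithium (Z)-carboxylate from 15 (CO2Li on C11, cis to the C6 chloride) | C[Si](C)(C)C#C[C@@H](O[Si](C)(C)C(C)(C)C)C[C@@]1(C)O[C@@H]1[C@H](Cl)/C(C=C)=C(\C(=O)O[Li])CO[Si](C)(C)C(C)(C)C | intermediate
17 | (5S)-3-{[(tert-butyldimethylsilyl)oxy]methyl}-5-{(2R,3R)-3-[(2S)-2-[(tert-butyldimethylsilyl)oxy]-4-(trimethylsilyl)but-3-yn-1-yl]-3-methyloxiran-2-yl}-4-ethenylfuran-2(5H)-one | C[Si](C)(C)C#C[C@@H](O[Si](C)(C)C(C)(C)C)C[C@@]1(C)O[C@@H]1[C@H]1OC(=O)C(CO[Si](C)(C)C(C)(C)C)=C1C=C | intermediate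
18 | (5S)-4-ethenyl-5-{(2R,3R)-3-[(2S)-2-hydroxybut-3-yn-1-yl]-3-methyloxiran-2-yl}-3-(hydroxymethyl)furan-2(5H)-one | C#C[C@@H](O)C[C@@]1(C)O[C@@H]1[C@H]1OC(=O)C(CO)=C1C=C | intermediate
19 | {(5S)-5-[(2R,3R)-3-[(2S)-2-acetoxybut-3-yn-1-yl]-3-methyloxiran-2-yl]-4-ethenyl-2-oxo-2,5-dihydrofuran-3-yl}methyl acetate | C#C[C@@H](OC(C)=O)C[C@@]1(C)O[C@@H]1[C@H]1OC(=O)C(COC(C)=O)=C1C=C | intermediate
20 | vicinal diol from dihydroxylation of the vinyl group of 19 (both epimers at the new carbinol) | C#C[C@@H](OC(C)=O)C[C@@]1(C)O[C@@H]1[C@H]1OC(=O)C(COC(C)=O)=C1C(O)CO | intermediate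
21 | {(5S)-5-[(2R,3R)-3-[(2S)-2-acetoxybut-3-yn-1-yl]-3-methyloxiran-2-yl]-4-formyl-2-oxo-2,5-dihydrofuran-3-yl}methyl acetate | C#C[C@@H](OC(C)=O)C[C@@]1(C)O[C@@H]1[C@H]1OC(=O)C(COC(C)=O)=C1C=O | intermediate
22 | B,B-diisopinocampheylborinate of alcohol 23 | C#C[C@@H](OC(C)=O)C[C@@]1(C)O[C@@H]1[C@H]1OC(=O)C(COC(C)=O)=C1[C@H](CC(C)=C)OB([C@@H]2C[C@@H]3C[C@@H](C3(C)C)[C@H]2C)[C@@H]2C[C@@H]3C[C@@H](C3(C)C)[C@H]2C | intermediate
23 | {(5S)-5-[(2R,3R)-3-[(2S)-2-acetoxybut-3-yn-1-yl]-3-methyloxiran-2-yl]-4-[(1S)-1-hydroxy-3-methylbut-3-en-1-yl]-2-oxo-2,5-dihydrofuran-3-yl}methyl acetate | C#C[C@@H](OC(C)=O)C[C@@]1(C)O[C@@H]1[C@H]1OC(=O)C(COC(C)=O)=C1[C@@H](O)CC(C)=C | intermediate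
24 | {(5S)-5-[(2R,3R)-3-[(2S)-2-acetoxybut-3-en-1-yl]-3-methyloxiran-2-yl]-4-[(1S)-1-hydroxy-3-methylbut-3-en-1-yl]-2-oxo-2,5-dihydrofuran-3-yl}methyl acetate | C=C[C@@H](OC(C)=O)C[C@@]1(C)O[C@@H]1[C@H]1OC(=O)C(COC(C)=O)=C1[C@@H](O)CC(C)=C | intermediate
25 | (1(10)Z,2S,4R,5R,6S,8S)-2,13-diacetoxy-4,5-epoxy-8-hydroxygermacra-1(10),7(11)-dien-12,6-olide | O[C@H]1C/C(C)=C\[C@@H](OC(C)=O)C[C@@]2(C)O[C@@H]2[C@H]2OC(=O)C(COC(C)=O)=C12 | intermediate
26 | (1(10)Z,2S,4R,5R,6S,8S)-2,13-diacetoxy-4,5-epoxy-8-(methacryloyloxy)germacra-1(10),7(11)-dien-12,6-olide | C=C(C)C(=O)O[C@H]1C/C(C)=C\[C@@H](OC(C)=O)C[C@@]2(C)O[C@@H]2[C@H]2OC(=O)C(COC(C)=O)=C12 | target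

Total step count: 17. Longest linear sequence: 17 steps (1 → 26).

Steps most likely to fail

1. Step 16 (ring-closing metathesis). What may go wrong: intermolecular cross-metathesis (oligomers) outruns closure of the strained ten-membered ring, or the ring closes to the E alkene. Fallback (sets out from 18, comes back at 25): a temporary silicon tether turns the closure into an eight-membered one in which only the Z alkene can form. Selective acetylation of the primary hydroxyl of 18 (AcCl, 2,4,6-collidine, −78 °C) should give the 13-monoacetate F1. Lemieux–Johnson cleavage as in step 13, via the vicinal diol F2, gives the hydroxy aldehyde F3. Brown methallylation as in step 14, via the borinate F4, gives the alkynyl diol F5, and Lindlar reduction as in step 15 gives the diene-diol F6. iPr2SiCl2 and imidazole at high dilution bridge the C2 and C8 hydroxyls as the cyclic diisopropylsilylene F7. Ring-closing metathesis with the same ruthenium catalyst then forms the bicyclic siloxane F8, HF·pyridine releases the macrocyclic diol F9, and acetylation of the less hindered allylic C2 hydroxyl (Ac2O, collidine, −40 °C) returns 25.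

2. Step 9 (invertive chlorination). What may go wrong: the alkoxyphosphonium ionises to the allyl cation, or the neighbouring epoxide oxygen takes part, so that configuration at C6 is lost instead of cleanly inverted. Fallback (sets out from 13, comes back at 17): the carbinol is inverted by oxidation and reduction instead of substitution. Dess–Martin periodinane should give the epoxy ketone F10. Zn(BH4)2 in Et2O at −20 °C, with hydride delivered to the zinc chelate of the ketone and epoxide oxygens, gives the erythro alcohol F11. Tosylation with retention (Ts2O, pyridine, DMAP) gives the tosylate F12. The carboxylative closure of step 10 (tBuLi, CO2, then DMPU), via the lithium carboxylate F13 and with displacement of tosylate instead of chloride, returns 17.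

3. Step 10 (key step). What may go wrong: the alkenyllithium eliminates the neighbouring silyloxide or attacks the allylic chloride before it is carboxylated, or O-alkylation by the lithium carboxylate is too slow. Fallback (sets out from 13, comes back at 17; step 9 is then not used): the lactone is closed through the hydroxyl instead. Deprotonation of 13 with MeLi and exchange with tBuLi at −78 °C give the alkoxide-chelated alkenyllithium F14, the lithium counterpart of chelate 11. CO2 and an acidic work-up give the hydroxy acid F15, which lactonises spontaneously with retention at C6 to 17 (acyl substitution in place of alkylation).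

Further compounds
F1 | step 16 | {(5S)-4-ethenyl-5-[(2R,3R)-3-[(2S)-2-hydroxybut-3-yn-1-yl]-3-methyloxiran-2-yl]-2-oxo-2,5-dihydrofuran-3-yl}methyl acetate | C#C[C@@H](O)C[C@@]1(C)O[C@@H]1[C@H]1OC(=O)C(COC(C)=O)=C1C=C
F2 | step 16 | vicinal diol from dihydroxylation of the vinyl group of F1 (both epimers at the new carbinol) | C#C[C@@H](O)C[C@@]1(C)O[C@@H]1[C@H]1OC(=O)C(COC(C)=O)=C1C(O)CO
F3 | step 16 | {(5S)-4-formyl-5-[(2R,3R)-3-[(2S)-2-hydroxybut-3-yn-1-yl]-3-methyloxiran-2-yl]-2-oxo-2,5-dihydrofuran-3-yl}methyl acetate | C#C[C@@H](O)C[C@@]1(C)O[C@@H]1[C@H]1OC(=O)C(COC(C)=O)=C1C=O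
F4 | step 16 | B,B-diisopinocampheylborinate of F5 | C#C[C@@H](O)C[C@@]1(C)O[C@@H]1[C@H]1OC(=O)C(COC(C)=O)=C1[C@H](CC(C)=C)OB([C@@H]2C[C@@H]3C[C@@H](C3(C)C)[C@H]2C)[C@@H]2C[C@@H]3C[C@@H](C3(C)C)[C@H]2C
F5 | step 16 | {(5S)-5-[(2R,3R)-3-[(2S)-2-hydroxybut-3-yn-1-yl]-3-methyloxiran-2-yl]-4-[(1S)-1-hydroxy-3-methylbut-3-en-1-yl]-2-oxo-2,5-dihydrofuran-3-yl}methyl acetate | C#C[C@@H](O)C[C@@]1(C)O[C@@H]1[C@H]1OC(=O)C(COC(C)=O)=C1[C@@H](O)CC(C)=C
F6 | step 16 | {(5S)-5-[(2R,3R)-3-[(2S)-2-hydroxybut-3-en-1-yl]-3-methyloxiran-2-yl]-4-[(1S)-1-hydroxy-3-methylbut-3-en-1-yl]-2-oxo-2,5-dihydrofuran-3-yl}methyl acetate | C=C[C@@H](O)C[C@@]1(C)O[C@@H]1[C@H]1OC(=O)C(COC(C)=O)=C1[C@@H](O)CC(C)=C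
F7 | step 16 | cyclic diisopropylsilylene of F6 (silicon bridging the C2 and C8 oxygens) | C=C[C@@H]1C[C@@]2(C)O[C@@H]2[C@H]2OC(=O)C(COC(C)=O)=C2[C@H](CC(C)=C)O[Si](C(C)C)(C(C)C)O1
F8 | step 16 | 2,8-O-diisopropylsilylene derivative of F9 (bicyclic siloxane, 1(10)Z) | CC(C)[Si]1(C(C)C)O[C@H]2C/C(C)=C\[C@@H](O1)C[C@@]3(C)O[C@@H]3[C@H]3OC(=O)C(COC(C)=O)=C23
F9 | step 16 | (1(10)Z,2S,4R,5R,6S,8S)-13-acetoxy-4,5-epoxy-2,8-dihydroxygermacra-1(10),7(11)-dien-12,6-olide | O[C@H]1C/C(C)=C\[C@@H](O)C[C@@]2(C)O[C@@H]2[C@H]2OC(=O)C(COC(C)=O)=C12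
F10 | step 9 | epoxy ketone from 13 (C6 carbonyl, epoxide and Z iodoalkene unchanged) | C[Si](C)(C)C#C[C@@H](O[Si](C)(C)C(C)(C)C)C[C@@]1(C)O[C@@H]1C(=O)/C(C=C)=C(\I)CO[Si](C)(C)C(C)(C)C
F11 | step 9 | erythro epoxy alcohol, the C6 epimer of 13 (C6 R) | C[Si](C)(C)C#C[C@@H](O[Si](C)(C)C(C)(C)C)C[C@@]1(C)O[C@@H]1[C@H](O)/C(C=C)=C(\I)CO[Si](C)(C)C(C)(C)C
F12 | step 9 | 4-methylbenzenesulfonate of F11 | C[Si](C)(C)C#C[C@@H](O[Si](C)(C)C(C)(C)C)C[C@@]1(C)O[C@@H]1[C@H](OS(=O)(=O)c1ccc(C)cc1)/C(C=C)=C(\I)CO[Si](C)(C)C(C)(C)C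
F13 | step 9 | lithium (Z)-carboxylate from F12 (CO2Li in place of iodine) | C[Si](C)(C)C#C[C@@H](O[Si](C)(C)C(C)(C)C)C[C@@]1(C)O[C@@H]1[C@H](OS(=O)(=O)c1ccc(C)cc1)/C(C=C)=C(\C(=O)O[Li])CO[Si](C)(C)C(C)(C)C
F14 | step 10 | lithium alkoxide alkenyllithium from 13 (O–Li on C6, Li in place of iodine) | C[Si](C)(C)C#C[C@@H](O[Si](C)(C)C(C)(C)C)C[C@@]1(C)O[C@@H]1[C@@H](O[Li])/C(C=C)=C(\[Li])CO[Si](C)(C)C(C)(C)C
F15 | step 10 | (Z)-hydroxy acid from F14 (CO2H on C11, cis to the C6 hydroxyl) | C[Si](C)(C)C#C[C@@H](O[Si](C)(C)C(C)(C)C)C[C@@]1(C)O[C@@H]1[C@@H](O)/C(C=C)=C(\C(O)=O)CO[Si](C)(C)C(C)(C)C
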